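**Plan**

- Locants: ring C1 (CHOH), C2 (epoxide C–CH3), C3 (epoxide CH), C4 (CH2), C5 (CH bearing the side chain), C6 (CH–O‑angeloyl); side chain C1' (C=CH2), C2' (CH–O‑angeloyl), C3' (CH2), C4'/C5' (oxirane CH/CMe2).
- Enabling feature: C1 lies between C2 and C6 and is 1,3 to C5. Read as a ketone with C2=C3 as an alkene, the ring is a 2‑methylcyclohex‑2‑enone substituted at C5, which is the 1,5‑dicarbonyl retron (C1 ketone / C3 aldehyde) of a Michael/aldol‑condensation [3+3] annulation.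
- Retrosynthesis: remove the ring epoxide oxygen and C1–OH (directed epoxidation, Luche reduction), the C6 oxygen (enolate oxidation) and the C4' oxygen (Shi epoxidation); cut C4'=C5' and C2'–C3' (cross‑metathesis, allylboration); remove the exocyclic CH2 (α‑methylenation); then cut C5–C6 and C2–C3 together to give enal 3 and β‑keto ester 4.
- Forward: the carbocycle is made first in one pot (step 2), the side chain is grown outward from C5 (steps 3–9), and the ring is oxygenated last at C6, C1 and C2/C3 (steps 10–13). The helpers are the tert‑butyl ester (lost in step 2), the C1 ketone level and the C2=C3 alkene (used in steps 12–13).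
- Stereochemistry: C5 from the aminocatalyst; C2' from reagent‑controlled allylboration; C4' from the Shi catalyst; C6 by trans‑hydroxylation then Mitsunobu inversion with angelic acid; C1 by hydride addition anti to the axial C6 ester; the epoxide by delivery from the C1 hydroxyl.

Key step: step 2

Remark: the kinetic C6 enolate of 16 is assumed to be oxidised anti to the C5 substituent (trans), as is usual for 5‑substituted cyclohex‑2‑enone dienolates, and step 11 then inverts this centre; compounds 1, 2, 4 and 12, the chiral amine, the (−)‑Ipc2B(allyl) solution and the Shi ketone are taken as purchased.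

**Step 1**
Reactants: 1 but‑3‑en‑1‑yl acetate; 2 (E)‑but‑2‑enal
Product: 3 (E)‑5‑oxopent‑3‑en‑1‑yl acetate
Conditions: 2 (5 equiv), second‑generation Grubbs catalyst (H2IMes)(PCy3)Cl2Ru=CHPh (2 mol%), CH2Cl2, 40 °C
Reagents that add atoms: none
Why: Olefin cross‑metathesis of a terminal alkene with an excess of the electron‑poor enal should give the (E)‑enal with loss of propene; no stereocentre is formed.

**Step 2**
Reactants: 3 (E)‑5‑oxopent‑3‑en‑1‑yl acetate; 4 tert‑butyl 3‑oxopentanoate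
Product: 7 2‑[(1S)‑4‑methyl‑5‑oxocyclohex‑3‑en‑1‑yl]ethyl acetate, via Michael adduct 5 (not isolated), via keto aldehyde 6 (not isolated)
Conditions: (S)‑2‑{bis[3,5‑bis(trifluoromethyl)phenyl](trimethylsilyloxy)methyl}pyrrolidine (10 mol%), PhCO2H (10 mol%), toluene, rt; then TsOH·H2O (20 mol%), toluene, 80 °C
Reagents that add atoms: none
Why: The (S)‑diarylprolinol silyl ether converts enal 3 into an (E)‑iminium ion, and the enol of β‑keto ester 4 adds to its β‑carbon (organocatalytic Michael addition, forming the C5–C6 bond) on the face not covered by the silyloxydiarylmethyl arm, so the C5 stereocentre is set by the catalyst. Warm TsOH then cleaves the tert‑butyl ester, the β‑keto acid decarboxylates to keto aldehyde 6, and the ethyl‑ketone enol closes onto the aldehyde by a 6‑(enolendo)‑exo‑trig aldol addition followed by dehydration, which forms the C2–C3 bond as the enone C=C. The closest known reaction type is the amine‑catalysed Michael/aldol‑condensation (Robinson‑type) [3+3] annulation of β‑keto esters with enals. The regiochemistry of ring closure is fixed by ring size, because the other α‑carbon of 6 could reach the aldehyde only through a four‑membered ring; 1,4‑ over 1,2‑addition is secured by the iminium ion and the soft 1,3‑dicarbonyl donor. C5 is never α to a carbonyl group in 5, 6 or 7 and should survive the acid stage, and the primary acetate is inert to both catalysts.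

**Step 3**
Reactants: 7 2‑[(1S)‑4‑methyl‑5‑oxocyclohex‑3‑en‑1‑yl]ethyl acetate
Product: 8 (5S)‑5‑(2‑hydroxyethyl)‑2‑methylcyclohex‑2‑en‑1‑one
Conditions: K2CO3 (0.2 equiv), MeOH, 0 °C
Reagents that add atoms: none
Why: Base‑catalysed transesterification (methanolysis) removes the primary acetate without touching the enone, and C5 is not enolisable.

**Step 4**
Reactants: 8 (5S)‑5‑(2‑hydroxyethyl)‑2‑methylcyclohex‑2‑en‑1‑one
Product: 9 2‑[(1S)‑4‑methyl‑5‑oxocyclohex‑3‑en‑1‑yl]acetaldehyde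
Conditions: Dess–Martin periodinane, CH2Cl2, 0 °C to rt
Reagents that add atoms: none
Why: Dess–Martin oxidation of the primary alcohol to the aldehyde under neutral conditions leaves the stereocentre untouched.

**Step 5**
Reactants: 9 2‑[(1S)‑4‑methyl‑5‑oxocyclohex‑3‑en‑1‑yl]acetaldehyde
Product: 10 2‑[(1R)‑4‑methyl‑5‑oxocyclohex‑3‑en‑1‑yl]prop‑2‑enal
Conditions: 37% aq. HCHO, pyrrolidine (10 mol%), EtCO2H (10 mol%), i‑PrOH, 45 °C
Reagents that add atoms: formaldehyde, C=O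
Why: Amine‑catalysed Mannich condensation with formaldehyde and elimination (aldehyde α‑methylenation) goes through the aldehyde enamine only, so the ring ketone is left alone and, as with other β‑branched aldehydes, the adjacent C5 stereocentre should not be touched (the descriptor changes by priority only).

**Step 6**
Reactants: 10 2‑[(1R)‑4‑methyl‑5‑oxocyclohex‑3‑en‑1‑yl]prop‑2‑enal
Product: 11 (5R)‑5‑[(3S)‑3‑hydroxyhexa‑1,5‑dien‑2‑yl]‑2‑methylcyclohex‑2‑en‑1‑one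
Conditions: (−)‑Ipc2B(allyl) (1 M in pentane), Et2O, −78 °C; then HOCH2CH2NH2, rt
Reagents that add atoms: (−)‑B‑allyldiisopinocampheylborane, C=CCB([C@@H]1C[C@@H]2C[C@H]([C@H]1C)C2(C)C)[C@@H]1C[C@@H]2C[C@H]([C@H]1C)C2(C)C
Why: Brown allylboration through a closed chair transition state; the isopinocampheyl groups derived from (+)‑α‑pinene should direct the allyl group to the face that gives the (S)‑carbinol at C2', as with other sp2‑substituted aldehydes, and the aldehyde reacts far faster than the ring ketone at −78 °C.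

**Step 7**
Reactants: 11 (5R)‑5‑[(3S)‑3‑hydroxyhexa‑1,5‑dien‑2‑yl]‑2‑methylcyclohex‑2‑en‑1‑one; 12 angelic acid [(2Z)‑2‑methylbut‑2‑enoic acid]
Product: 14 (3S)‑2‑[(1R)‑4‑methyl‑5‑oxocyclohex‑3‑en‑1‑yl]hexa‑1,5‑dien‑3‑yl (2Z)‑2‑methylbut‑2‑enoate, via mixed anhydride 13 (not isolated)
Conditions: 12, 2,4,6‑Cl3C6H2COCl, Et3N, toluene, rt; then 11, 80 °C
Reagents that add atoms: none
Why: Yamaguchi‑type esterification via mixed anhydride 13 acylates the hindered allylic alcohol with retention at C2'; leaving out a nucleophilic pyridine catalyst is meant to keep the (Z)‑geometry of the angelate.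

**Step 8**
Reactants: 14 (3S)‑2‑[(1R)‑4‑methyl‑5‑oxocyclohex‑3‑en‑1‑yl]hexa‑1,5‑dien‑3‑yl (2Z)‑2‑methylbut‑2‑enoate
Product: 15 (3S)‑6‑methyl‑2‑[(1R)‑4‑methyl‑5‑oxocyclohex‑3‑en‑1‑yl]hepta‑1,5‑dien‑3‑yl (2Z)‑2‑methylbut‑2‑enoate
Conditions: 2‑methylbut‑2‑ene (excess), second‑generation Grubbs catalyst (H2IMes)(PCy3)Cl2Ru=CHPh (5 mol%), CH2Cl2, 40 °C
Reagents that add atoms: 2‑methylbut‑2‑ene, CC=C(C)C
Why: Olefin cross‑metathesis with 2‑methylbut‑2‑ene turns the terminal vinyl group into the prenyl‑type trisubstituted alkene with loss of propene; the 1,1‑disubstituted alkene, the enone and the angelate are too hindered or electron‑poor to take part.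

**Step 9**
Reactants: 15 (3S)‑6‑methyl‑2‑[(1R)‑4‑methyl‑5‑oxocyclohex‑3‑en‑1‑yl]hepta‑1,5‑dien‑3‑yl (2Z)‑2‑methylbut‑2‑enoate
Product: 16 (2S)‑1‑[(2R)‑3,3‑dimethyloxiran‑2‑yl]‑3‑[(1R)‑4‑methyl‑5‑oxocyclohex‑3‑en‑1‑yl]but‑3‑en‑2‑yl (2Z)‑2‑methylbut‑2‑enoate
Conditions: D‑fructose‑derived Shi ketone (30 mol%), Oxone, K2CO3, Bu4NHSO4, MeCN/CH2(OMe)2/aq. Na2B4O7–Na2EDTA buffer, 0 °C
Reagents that add atoms: potassium peroxymonosulfate (Oxone, KHSO5), [K+].[O-]S(=O)(=O)OO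
Why: Shi asymmetric epoxidation; the chiral dioxirane attacks the most electron‑rich (trisubstituted) alkene through a spiro transition state and should set (R) at C4' under catalyst control, while the enone, the angelate and the 1,1‑disubstituted alkene react much more slowly.

**Step 10**
Reactants: 16 (2S)‑1‑[(2R)‑3,3‑dimethyloxiran‑2‑yl]‑3‑[(1R)‑4‑methyl‑5‑oxocyclohex‑3‑en‑1‑yl]but‑3‑en‑2‑yl (2Z)‑2‑methylbut‑2‑enoate
Product: 17 (2S)‑1‑[(2R)‑3,3‑dimethyloxiran‑2‑yl]‑3‑[(1S,6S)‑6‑hydroxy‑4‑methyl‑5‑oxocyclohex‑3‑en‑1‑yl]but‑3‑en‑2‑yl (2Z)‑2‑methylbut‑2‑enoate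
Conditions: KN(SiMe3)2, THF, −78 °C; then 3‑phenyl‑2‑(phenylsulfonyl)oxaziridine, −78 °C; AcOH quench
Reagents that add atoms: 3‑phenyl‑2‑(phenylsulfonyl)oxaziridine (Davis oxaziridine), O=S(=O)(N1OC1c1ccccc1)c1ccccc1
Why: Kinetic deprotonation at the α'‑carbon C6 gives the cross‑conjugated dienolate, which the Davis oxaziridine should oxidise on the face anti to the C5 substituent (C6–OH trans to the side chain); the ketone is deprotonated much faster than the ester at −78 °C.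

**Step 11**
Reactants: 17 (2S)‑1‑[(2R)‑3,3‑dimethyloxiran‑2‑yl]‑3‑[(1S,6S)‑6‑hydroxy‑4‑methyl‑5‑oxocyclohex‑3‑en‑1‑yl]but‑3‑en‑2‑yl (2Z)‑2‑methylbut‑2‑enoate; 12 angelic acid
Product: 18 (2S)‑1‑[(2R)‑3,3‑dimethyloxiran‑2‑yl]‑3‑[(1S,6R)‑4‑methyl‑6‑{[(2Z)‑2‑methylbut‑2‑enoyl]oxy}‑5‑oxocyclohex‑3‑en‑1‑yl]but‑3‑en‑2‑yl (2Z)‑2‑methylbut‑2‑enoate
Conditions: 12, PPh3, DIAD, toluene, 0 °C to rt
Reagents that add atoms: none
Why: Mitsunobu esterification; SN2 displacement of the α‑keto oxyphosphonium ion by angelate inverts C6, which places the angeloyloxy group cis to the C5 side chain under neutral conditions that keep the (Z)‑ester geometry.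

**Step 12**
Reactants: 18 (2S)‑1‑[(2R)‑3,3‑dimethyloxiran‑2‑yl]‑3‑[(1S,6R)‑4‑methyl‑6‑{[(2Z)‑2‑methylbut‑2‑enoyl]oxy}‑5‑oxocyclohex‑3‑en‑1‑yl]but‑3‑en‑2‑yl (2Z)‑2‑methylbut‑2‑enoate
Product: 19 (2S)‑1‑[(2R)‑3,3‑dimethyloxiran‑2‑yl]‑3‑[(1S,5S,6R)‑5‑hydroxy‑4‑methyl‑6‑{[(2Z)‑2‑methylbut‑2‑enoyl]oxy}cyclohex‑3‑en‑1‑yl]but‑3‑en‑2‑yl (2Z)‑2‑methylbut‑2‑enoate
Conditions: NaBH4, CeCl3·7H2O, MeOH, −78 °C
Reagents that add atoms: none
Why: Luche 1,2‑reduction; hydride should add axially to the enone carbonyl from the face anti to the pseudo‑axial C6 acyloxy group (Felkin–Anh sense, as in the reduction of carvone to cis‑carveol), giving the C1 hydroxyl cis to the C6 ester and the C5 side chain, while esters and the epoxide are inert at −78 °C.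

**Step 13**
Reactants: 19 (2S)‑1‑[(2R)‑3,3‑dimethyloxiran‑2‑yl]‑3‑[(1S,5S,6R)‑5‑hydroxy‑4‑methyl‑6‑{[(2Z)‑2‑methylbut‑2‑enoyl]oxy}cyclohex‑3‑en‑1‑yl]but‑3‑en‑2‑yl (2Z)‑2‑methylbut‑2‑enoate
Product: 20 (1R,2R,3R,4S,6S)‑4‑[(3S)‑4‑[(2R)‑3,3‑dimethyloxiran‑2‑yl]‑3‑{[(2Z)‑2‑methylbut‑2‑enoyl]oxy}but‑1‑en‑2‑yl]‑2‑hydroxy‑1‑methyl‑7‑oxabicyclo[4.1.0]heptan‑3‑yl (2Z)‑2‑methylbut‑2‑enoate (target)
Conditions: VO(acac)2 (5 mol%), t‑BuOOH (decane), CH2Cl2, 0 °C to rt
Reagents that add atoms: tert‑butyl hydroperoxide, CC(C)(C)OO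
Why: Hydroxyl‑directed epoxidation; the vanadium alkoxide of the allylic alcohol delivers the peroxide oxygen to C2=C3 on the face of the C1 hydroxyl, giving the cis epoxy alcohol, and alkenes without an allylic hydroxyl should not react.

**Compound list**

1 | but‑3‑en‑1‑yl acetate | C=CCCOC(C)=O | starting material
2 | (E)‑but‑2‑enal | C/C=C/C=O | starting material
3 | (E)‑5‑oxopent‑3‑en‑1‑yl acetate | CC(=O)OCC/C=C/C=O | intermediate
4 | tert‑butyl 3‑oxopentanoate | CCC(=O)CC(=O)OC(C)(C)C | starting material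
5 | tert‑butyl (3R)‑3‑(2‑acetoxyethyl)‑5‑oxo‑2‑propanoylpentanoate (C2 epimers; Michael adduct) | CC(=O)OCC[C@@H](C(C(=O)OC(C)(C)C)C(=O)CC)CC=O | intermediate
6 | (3R)‑5‑oxo‑3‑(2‑oxoethyl)heptyl acetate (keto aldehyde) | CC(=O)OCC[C@@H](CC(=O)CC)CC=O | intermediate
7 | 2‑[(1S)‑4‑methyl‑5‑oxocyclohex‑3‑en‑1‑yl]ethyl acetate | CC(=O)OCC[C@@H]1CC=C(C)C(=O)C1 | intermediate
8 | (5S)‑5‑(2‑hydroxyethyl)‑2‑methylcyclohex‑2‑en‑1‑one | OCC[C@@H]1CC=C(C)C(=O)C1 | intermediate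
9 | 2‑[(1S)‑4‑methyl‑5‑oxocyclohex‑3‑en‑1‑yl]acetaldehyde | O=CC[C@@H]1CC=C(C)C(=O)C1 | intermediate
10 | 2‑[(1R)‑4‑methyl‑5‑oxocyclohex‑3‑en‑1‑yl]prop‑2‑enal | C=C(C=O)[C@@H]1CC=C(C)C(=O)C1 | intermediate
11 | (5R)‑5‑[(3S)‑3‑hydroxyhexa‑1,5‑dien‑2‑yl]‑2‑methylcyclohex‑2‑en‑1‑one | C=C([C@H](CC=C)O)[C@@H]1CC=C(C)C(=O)C1 | intermediate
12 | angelic acid, (2Z)‑2‑methylbut‑2‑enoic acid | C/C=C(/C)C(=O)O | starting material
13 | (2Z)‑2‑methylbut‑2‑enoic 2,4,6‑trichlorobenzoic anhydride (mixed anhydride) | C/C=C(/C)C(=O)OC(=O)c1c(Cl)cc(Cl)cc1Cl | intermediate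
14 | (3S)‑2‑[(1R)‑4‑methyl‑5‑oxocyclohex‑3‑en‑1‑yl]hexa‑1,5‑dien‑3‑yl (2Z)‑2‑methylbut‑2‑enoate | C=C([C@H](CC=C)OC(=O)/C(C)=C\C)[C@@H]1CC=C(C)C(=O)C1 | intermediate
15 | (3S)‑6‑methyl‑2‑[(1R)‑4‑methyl‑5‑oxocyclohex‑3‑en‑1‑yl]hepta‑1,5‑dien‑3‑yl (2Z)‑2‑methylbut‑2‑enoate | C=C([C@H](CC=C(C)C)OC(=O)/C(C)=C\C)[C@@H]1CC=C(C)C(=O)C1 | intermediate
16 | (2S)‑1‑[(2R)‑3,3‑dimethyloxiran‑2‑yl]‑3‑[(1R)‑4‑methyl‑5‑oxocyclohex‑3‑en‑1‑yl]but‑3‑en‑2‑yl (2Z)‑2‑methylbut‑2‑enoate | C=C([C@H](C[C@H]1OC1(C)C)OC(=O)/C(C)=C\C)[C@@H]1CC=C(C)C(=O)C1 | intermediate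
17 | (2S)‑1‑[(2R)‑3,3‑dimethyloxiran‑2‑yl]‑3‑[(1S,6S)‑6‑hydroxy‑4‑methyl‑5‑oxocyclohex‑3‑en‑1‑yl]but‑3‑en‑2‑yl (2Z)‑2‑methylbut‑2‑enoate | C=C([C@H](C[C@H]1OC1(C)C)OC(=O)/C(C)=C\C)[C@@H]1CC=C(C)C(=O)[C@H]1O | intermediate
18 | (2S)‑1‑[(2R)‑3,3‑dimethyloxiran‑2‑yl]‑3‑[(1S,6R)‑4‑methyl‑6‑{[(2Z)‑2‑methylbut‑2‑enoyl]oxy}‑5‑oxocyclohex‑3‑en‑1‑yl]but‑3‑en‑2‑yl (2Z)‑2‑methylbut‑2‑enoate | C=C([C@H](C[C@H]1OC1(C)C)OC(=O)/C(C)=C\C)[C@@H]1CC=C(C)C(=O)[C@@H]1OC(=O)/C(C)=C\C | intermediate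
19 | (2S)‑1‑[(2R)‑3,3‑dimethyloxiran‑2‑yl]‑3‑[(1S,5S,6R)‑5‑hydroxy‑4‑methyl‑6‑{[(2Z)‑2‑methylbut‑2‑enoyl]oxy}cyclohex‑3‑en‑1‑yl]but‑3‑en‑2‑yl (2Z)‑2‑methylbut‑2‑enoate | C=C([C@H](C[C@H]1OC1(C)C)OC(=O)/C(C)=C\C)[C@@H]1CC=C(C)[C@H](O)[C@@H]1OC(=O)/C(C)=C\C | intermediate
20 | (1R,2R,3R,4S,6S)‑4‑[(3S)‑4‑[(2R)‑3,3‑dimethyloxiran‑2‑yl]‑3‑{[(2Z)‑2‑methylbut‑2‑enoyl]oxy}but‑1‑en‑2‑yl]‑2‑hydroxy‑1‑methyl‑7‑oxabicyclo[4.1.0]heptan‑3‑yl (2Z)‑2‑methylbut‑2‑enoate | C=C([C@H](C[C@H]1OC1(C)C)OC(=O)/C(C)=C\C)[C@@H]1C[C@@H]2O[C@]2(C)[C@H](O)[C@@H]1OC(=O)/C(C)=C\C | target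

**Totals and risks**

Total step count: 13. Longest linear sequence: 13 steps (1 → 20; compounds 2, 4 and 12 are purchased).

Steps most likely to fail, with fallbacks:

1. Step 11. The oxyphosphonium ion of the hindered α‑keto carbinol may eliminate toward the cross‑conjugated dienone, or the displacement by the weakly nucleophilic, hindered angelate may be incomplete. The fallback sets out from 17. Sulfonylation with Tf2O and 2,6‑lutidine in CH2Cl2 at −78 °C should give the α‑keto triflate (2S)‑1‑[(2R)‑3,3‑dimethyloxiran‑2‑yl]‑3‑[(1S,6S)‑4‑methyl‑5‑oxo‑6‑{[(trifluoromethyl)sulfonyl]oxy}cyclohex‑3‑en‑1‑yl]but‑3‑en‑2‑yl (2Z)‑2‑methylbut‑2‑enoate F1. Displacement of this isolated sulfonate with cesium angelate (from 12 and Cs2CO3, 18‑crown‑6, toluene) should proceed with inversion and comes back to the route at 18.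

2. Step 10. The potassium enolate or the new alkoxide may take up the C2' angeloyl group by acyl transfer, the enolate may add to the sulfonimine by‑product, or facial selectivity may be poor. The fallback sets out from 16. Enolisation with KN(SiMe3)2 in the presence of Me3SiCl (internal quench, THF, −78 °C) should trap the kinetic enolate as the cross‑conjugated silyl dienol ether (2S)‑1‑[(2R)‑3,3‑dimethyloxiran‑2‑yl]‑3‑[(1R)‑4‑methyl‑5‑[(trimethylsilyl)oxy]cyclohexa‑3,5‑dien‑1‑yl]but‑3‑en‑2‑yl (2Z)‑2‑methylbut‑2‑enoate F2. Rubottom oxidation of this electron‑rich diene with dimethyldioxirane in acetone at −78 °C, again anti to the C5 substituent, followed by mild desilylation on work‑up, comes back to the route at 17.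

3. Step 7. The activated angeloyl unit may isomerise to the (E)‑isomer (tiglate), or acylation of the hindered allylic alcohol may be sluggish. The fallback sets out from 10. Allylboration with the enantiomeric reagent (+)‑Ipc2B(allyl) should give the epimeric carbinol (5R)‑5‑[(3R)‑3‑hydroxyhexa‑1,5‑dien‑2‑yl]‑2‑methylcyclohex‑2‑en‑1‑one F3. Mitsunobu esterification of F3 with 12 (PPh3, DIAD, toluene) introduces the ester by SN2 inversion at carbon under neutral conditions, with no activated acyl species, and comes back to the route at 14.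

**Further compounds**

F1 | step 11 | (2S)‑1‑[(2R)‑3,3‑dimethyloxiran‑2‑yl]‑3‑[(1S,6S)‑4‑methyl‑5‑oxo‑6‑{[(trifluoromethyl)sulfonyl]oxy}cyclohex‑3‑en‑1‑yl]but‑3‑en‑2‑yl (2Z)‑2‑methylbut‑2‑enoate | C=C([C@H](C[C@H]1OC1(C)C)OC(=O)/C(C)=C\C)[C@@H]1CC=C(C)C(=O)[C@H]1OS(=O)(=O)C(F)(F)F
F2 | step 10 | (2S)‑1‑[(2R)‑3,3‑dimethyloxiran‑2‑yl]‑3‑[(1R)‑4‑methyl‑5‑[(trimethylsilyl)oxy]cyclohexa‑3,5‑dien‑1‑yl]but‑3‑en‑2‑yl (2Z)‑2‑methylbut‑2‑enoate | C=C([C@H](C[C@H]1OC1(C)C)OC(=O)/C(C)=C\C)[C@@H]1CC=C(C)C(O[Si](C)(C)C)=C1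
F3 | step 7 | (5R)‑5‑[(3R)‑3‑hydroxyhexa‑1,5‑dien‑2‑yl]‑2‑methylcyclohex‑2‑en‑1‑one | C=C([C@@H](CC=C)O)[C@@H]1CC=C(C)C(=O)C1
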